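## Analysis of the target

The target is a biflavonoid: C3 of a naringenin-type flavanone (rings A, C and B) is bonded to C3' of an apigenin-type flavone (benzo ring D, pyranone ring F, and the 4-hydroxyphenyl ring E that carries the link). The only stereocentres are C2 and C3 of ring C. They are adjacent, each bears an aryl group, and the configuration is (2R,3S), which places the two aryl groups trans and both equatorial. Both centres are labile in the target: C3 is benzylic and α to the C4 ketone, and C2 is the β-aryloxy carbon of the same ketone, so base can enolise C3 or open ring C by retro-oxa-Michael reaction. The free hydroxyl of ring E sits two carbons from C4 and can close a furan ring onto the ketone under acid. Six phenols have to be carried protected and released without acid or base. The difficulty is therefore the absolute control of two contiguous, aryl-bearing, epimerisable centres and the crowded bond from C3 to an ortho-substituted ring, not the carbon count. The route rests on one structural reading: with C4 at the ether oxidation level, ring C is a 2,3-trans-diarylchroman, in which O1–C8a–C4a–C4 is the heterodiene of an ortho-quinone methide obtainable from a salicylaldehyde, and C2–C3 with its two aryl groups is an (E)-stilbene.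

## Retrosynthetic reasoning

**Target 20 back to 19.** Only oxygen–benzyl bonds are cut: five benzyl ethers and one benzyl carbonate on the ring E oxygen. All six are chosen to fall in a single neutral hydrogenolysis, so the free polyphenol, with its enolisable C3 and its hydroxyl next to the ketone, never meets acid or base.

**19 back to 17 through 18.** The C4 carbonyl is traced to a C4 methyl ether by way of the C4 alcohol. This keeps C3 free of an acidifying carbonyl until the penultimate step. Going forward, the doubly activated benzylic ether must be exchanged for hydroxyl and the alcohol oxidised, with the carbonate intact. The C4 configuration is deliberately destroyed, so it never has to be controlled.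

**17 back to 13, 11 and 14.** C3–C4 and O1–C2 are cut together, which is the retro-[4+2] opening of ring C. The cut is made here because it returns ring A as the simple salicylaldehyde 13 and the C2–C3 unit as stilbene 11, whose (E) geometry already encodes the trans relationship. Both stereocentres then arise in one catalytic event while neither is next to a carbonyl. The flavone half is a spectator. Orthoformate 14 supplies the C4 methoxy group and turns the aldehyde into the ionisable acetal. The forward reaction must be regioselective (C4 to the alkene carbon bearing ring E), enantioselective, and chemoselective for the stilbene over the chromone double bond.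

**13 back to 12.** Two O-benzyl bonds are cut. The hydroxyl left free is the chelated one, which becomes O1.

**11 back to 10 and 9.** The ring E oxygen changes its protecting group, from a methoxymethyl ether to a benzyl carbonate. The ether is needed because the flavone is built under strong base. The carbonate is needed afterwards for three reasons: it makes ring E a poor donor, which fixes the regiochemistry of the cycloaddition; it blocks the phenol as a nucleophile toward C4; and it is removed at the end together with the benzyl ethers.

**9 back to 6 and 8.** The bond between ring E and the vinyl carbon is cut, a Heck disconnection. It gives the (E)-alkene directly from an aryl bromide and a terminal styrene, and it brings the alkene in only after the oxidative flavone synthesis. Styrene 8 comes from aldehyde 7 by one-carbon olefination.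

**6 back to 5, and 5 back to 2 and 4.** Ring F is opened at O1–C2 (oxidative cyclisation of a 2'-hydroxychalcone) and then at C2–C3 (crossed aldol condensation). This is the shortest dependable flavone synthesis, and it tolerates the bromide needed for the Heck step.

**2 back to 1, and 4 back to 3.** These are protections only: selective dibenzylation of the acetophenone, and methoxymethylation of the bromophenol aldehyde.

## Alternatives that were turned down

**Alternative 1:** Ring A is disconnected at C4a–C8a and unfolded into an open polyketide chain, so the two stereocentres are made first on an acyclic aldol-type unit and the phloroglucinol ring is folded last.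

- **Forward key step.** Dioxinone A2 is heated in methanol, which opens the dioxinone to a β-keto ester terminus. Mg(OMe)2 then drives Claisen condensation of the central methylene (the future C4a) onto the ester carbon (the future C8a), and aromatisation gives acylphloroglucinol A1.
- **For.** Every step has close precedent, so on that point it is stronger than the chosen route. Ring A also appears with its hydroxyls free.
- **Against.** A2 and A1 are α-aryl β-silyloxy ketones. In hot basic methanol the acidic α-aryl C–H invites β-elimination to an α-aryl chalcone and retro-aldol cleavage, and either erases both centres. After A1, ring C must still be closed by O1 displacing the C2 oxygen with inversion at a para-alkoxybenzylic carbon that will ionise. The C2 configuration set in the aldol is therefore not reliably transmitted, and the trans outcome rests on thermodynamics. The polyketide chain costs many linear steps to build a ring that can be bought as 12.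
- **Comparison.** The chosen route gives up precedent for its key step. In return it takes ring A from the shelf, creates both centres in one convergent step, and never exposes them to base.

**Alternative 2:** C2–C3 and O1–C8a are cut, so ring C is made as a dihydropyranone from aldehyde 7 and diene A4 before ring A exists.

- **Forward key step.** Ti(OiPr)4 with the matching BINOL enantiomer catalyses the hetero-Diels–Alder addition of 7 to A4, and acidic work-up gives enone A3.
- **For.** Titanium–BINOL cycloadditions of aryl aldehydes with Danishefsky-type dienes are established, so the key step is closer to known chemistry than the chosen one. It uses the same building block 7 and delivers the C4 ketone directly.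
- **Against.** A4 carries a bulky ortho-substituted aryl group at its reacting terminus, which lowers reactivity and makes the cis/trans outcome uncertain. Its chromone carbonyl competes for the titanium centre. In A3, C3 is benzylic and α to an enone from the moment it forms. The whole of ring A (four carbons, two oxygens, then aromatisation) must then be annulated onto C5–C6 of A3 by enolate chemistry, a multi-step sequence in which C3 can epimerise and C2 can be lost by β-elimination of the ring oxygen.
- **Comparison.** The chosen route has three steps after its key step and none is basic. What it gives up is the better precedent for the ring-forming step.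

**Alternative 3:** Only O1–C2 is cut. Precursor A6 already carries the C3 centre, and ring C is closed oxidatively.

- **Forward key step.** Anodic two-electron oxidation of the 4-hydroxybenzyl group of A6 gives para-quinone methide A7. The ortho-hydroxyl of ring A adds to it in a 1,6-sense and gives A5, with the C2 aryl group trans to the C3 aryl group.
- **For.** No redox adjustment at C4 is needed: A5 is the target apart from five benzyl groups, so after the key step this alternative is stronger on step economy. The oxidation is reagent-free.
- **Against.** All stereochemical information rests on the one centre of A6, a C–H flanked by an aryl ketone and ring E, which enolises easily. In A7 the same C–H is vinylogously acidified as well. Tautomerisation of A7 to an achiral α-aryl chalcone, which would cyclise to racemic material, competes with ring closure. Making A6 as a single enantiomer is itself an unsolved asymmetric α-functionalisation of a racemisation-prone ketone. The anode must also distinguish one phenol from the ring A phenol and from five benzyloxyarenes.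
- **Comparison.** The chosen route sets both centres together under catalyst control while C4 is an ether, so neither centre is acidic until the penultimate step. It pays for this with two redox-adjusting steps.

Key step: step 10

## Route

Assumption: the sense of induction of the chiral acid in step 10 cannot be read from the structures. The (R)-catalyst is written, and its mirror image is to be used if a first run gives the enantiomeric series.

Remark: C3 carries the descriptor R in 17 and 18 and S in 19 and 20. The arrangement in space is the same; only the CIP ranking of C2 against C4 changes when C4 becomes a carbonyl.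

Step 1
Reactants: 1 2,4,6-trihydroxyacetophenone
Product: 2 1-[2,4-bis(benzyloxy)-6-hydroxyphenyl]ethan-1-one
Conditions: BnBr (2.05 equiv), K2CO3, DMF, rt
Reagents that add atoms: benzyl bromide, BrCc1ccccc1
Why: Williamson etherification; the para hydroxyl and one ortho hydroxyl are alkylated, while the remaining ortho hydroxyl is held in a hydrogen bond to the acetyl carbonyl and should stay free.

Step 2
Reactants: 3 3-bromo-4-hydroxybenzaldehyde
Product: 4 3-bromo-4-(methoxymethoxy)benzaldehyde
Conditions: MOMCl, iPr2NEt, CH2Cl2, 0 °C to rt
Reagents that add atoms: chloromethyl methyl ether, COCCl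
Why: Methoxymethyl ether formation; the acetal-type ether is stable to the strong base of the next step and can later be removed without touching benzyl ethers.

Step 3
Reactants: 2 1-[2,4-bis(benzyloxy)-6-hydroxyphenyl]ethan-1-one, 4 3-bromo-4-(methoxymethoxy)benzaldehyde
Product: 5 (E)-1-[2,4-bis(benzyloxy)-6-hydroxyphenyl]-3-[3-bromo-4-(methoxymethoxy)phenyl]prop-2-en-1-one
Conditions: KOH (50% aq), EtOH/THF, rt
Reagents that add atoms: none
Why: Claisen–Schmidt condensation of a methyl ketone with a non-enolisable aldehyde; dehydration of the aldol should give the conjugated (E)-chalcone.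

Step 4
Reactants: 5 (E)-1-[2,4-bis(benzyloxy)-6-hydroxyphenyl]-3-[3-bromo-4-(methoxymethoxy)phenyl]prop-2-en-1-one
Product: 6 5,7-bis(benzyloxy)-2-[3-bromo-4-(methoxymethoxy)phenyl]-4H-chromen-4-one
Conditions: iodine (10 mol%), DMSO, 120 °C
Reagents that add atoms: none
Why: Iodine/DMSO oxidative cyclisation of a 2'-hydroxychalcone: oxa-Michael closure of the phenol onto the enone, then iodine-mediated dehydrogenation with DMSO as terminal oxidant; benzyl ethers and the aryl bromide are tolerated.

Step 5
Reactants: 7 4-(benzyloxy)benzaldehyde
Product: 8 1-(benzyloxy)-4-ethenylbenzene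
Conditions: Ph3PCH3Br, KOtBu, THF, 0 °C to rt
Reagents that add atoms: methyltriphenylphosphonium bromide, C[P+](c1ccccc1)(c1ccccc1)c1ccccc1.[Br-]
Why: Wittig methylenation with the non-stabilised ylide made in the flask; it converts the aldehyde into the terminal alkene and leaves the benzyl ether alone.

Step 6
Reactants: 6 5,7-bis(benzyloxy)-2-[3-bromo-4-(methoxymethoxy)phenyl]-4H-chromen-4-one, 8 1-(benzyloxy)-4-ethenylbenzene
Product: 9 5,7-bis(benzyloxy)-2-{3-[(E)-2-(4-(benzyloxy)phenyl)ethenyl]-4-(methoxymethoxy)phenyl}-4H-chromen-4-one
Conditions: Pd(OAc)2 (5 mol%), P(o-tol)3 (10 mol%), Et3N, DMF, 100 °C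
Reagents that add atoms: none
Why: Mizoroki–Heck reaction: the aryl bromide adds oxidatively to zerovalent palladium, the styrene inserts at its unsubstituted terminus, and syn β-hydride elimination should give the (E)-stilbene; the trisubstituted, electron-poor chromone C2=C3 bond does not insert.

Step 7
Reactants: 9 5,7-bis(benzyloxy)-2-{3-[(E)-2-(4-(benzyloxy)phenyl)ethenyl]-4-(methoxymethoxy)phenyl}-4H-chromen-4-one
Product: 10 5,7-bis(benzyloxy)-2-{3-[(E)-2-(4-(benzyloxy)phenyl)ethenyl]-4-hydroxyphenyl}-4H-chromen-4-one
Conditions: HCl (2 M aq), MeOH/THF, 45 °C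
Reagents that add atoms: none
Why: Acid-catalysed acetal cleavage of the methoxymethyl ether by transacetalisation to methanol; aryl benzyl ethers and the stilbene should survive dilute acid at this temperature.

Step 8
Reactants: 10 5,7-bis(benzyloxy)-2-{3-[(E)-2-(4-(benzyloxy)phenyl)ethenyl]-4-hydroxyphenyl}-4H-chromen-4-one
Product: 11 benzyl 4-[5,7-bis(benzyloxy)-4-oxo-4H-chromen-2-yl]-2-[(E)-2-(4-(benzyloxy)phenyl)ethenyl]phenyl carbonate
Conditions: CbzCl, Et3N, DMAP (cat.), CH2Cl2, 0 °C
Reagents that add atoms: benzyl chloroformate, O=C(Cl)OCc1ccccc1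
Why: O-acylation of the phenol with a chloroformate; the aryl benzyl carbonate makes ring E a poor donor, blocks the phenol as a nucleophile, and is later cleaved by the same hydrogenolysis as the ethers.

Step 9
Reactants: 12 2,4,6-trihydroxybenzaldehyde
Product: 13 2,4-bis(benzyloxy)-6-hydroxybenzaldehyde
Conditions: BnBr (2.05 equiv), K2CO3, DMF, rt
Reagents that add atoms: benzyl bromide, BrCc1ccccc1
Why: Williamson etherification with the same selectivity as step 1; the hydroxyl chelated to the formyl group is left free and later becomes O1.

Step 10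
Reactants: 13 2,4-bis(benzyloxy)-6-hydroxybenzaldehyde, 11 benzyl 4-[5,7-bis(benzyloxy)-4-oxo-4H-chromen-2-yl]-2-[(E)-2-(4-(benzyloxy)phenyl)ethenyl]phenyl carbonate, 14 trimethyl orthoformate
Product: 17 benzyl 2-[(2R,3R,4R)-5,7-bis(benzyloxy)-2-(4-(benzyloxy)phenyl)-4-methoxychroman-3-yl]-4-[5,7-bis(benzyloxy)-4-oxo-4H-chromen-2-yl]phenyl carbonate (2,3-trans-3,4-trans), via dimethyl acetal 15 (not isolated), via 4-methoxy ortho-quinone methide 16 (not isolated)
Conditions: (R)-3,3'-bis(2,4,6-triisopropylphenyl)-1,1'-binaphthyl-2,2'-diyl N-triflylphosphoramide (10 mol%), HC(OMe)3 (2 equiv), CH2Cl2/toluene, −30 °C to 0 °C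
Reagents that add atoms: trimethyl orthoformate 14, COC(OC)OC
Why: Proposed new method: the acid converts 13 and 14 into acetal 15 and ionises it to the O-protonated form of 16, an aryl-stabilised oxocarbenium ion held by the chiral phosphoramide anion through the phenolic O–H; the stilbene carbon bearing the carbonate-substituted ring E attacks C4, and the cation developing at C2, stabilised by the 4-benzyloxyphenyl ring, is captured by O1. The closest known reaction types are the acid-promoted three-component synthesis of 4-alkoxyflavans from salicylaldehydes, orthoformates and styrenes, and chiral phosphoric acid-catalysed [4+2] cycloadditions of ortho-quinone methides with styrenes; their combination with a 1,2-diarylethene under a chiral N-triflyl phosphoramide has not been shown. Ring C closes as the six-membered ring of an asynchronous inverse-demand oxa-[4+2] cycloaddition, C3–C4 first and O1–C2 second. C3 is set in the C–C bond-forming event, where the chiral counter-anion selects the alkene face that meets the oxocarbenium ion; C2 follows from the (E) geometry, carried into the 2,3-trans relationship because the cation collapses before it rotates and because the diequatorial arrangement is also the stable one; C4 takes the all-equatorial position, may equilibrate by re-ionisation, and is erased in step 12. The step needs regioselectivity, secured by the donor 4-benzyloxyphenyl ring against the acceptor carbonate on ring E; chemoselectivity for the stilbene over the electron-poor chromone C2=C3 bond; and enantioselectivity from the catalyst.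

Step 11
Reactants: 17 benzyl 2-[(2R,3R,4R)-5,7-bis(benzyloxy)-2-(4-(benzyloxy)phenyl)-4-methoxychroman-3-yl]-4-[5,7-bis(benzyloxy)-4-oxo-4H-chromen-2-yl]phenyl carbonate
Product: 18 benzyl 2-[(2R,3R)-5,7-bis(benzyloxy)-2-(4-(benzyloxy)phenyl)-4-hydroxychroman-3-yl]-4-[5,7-bis(benzyloxy)-4-oxo-4H-chromen-2-yl]phenyl carbonate (either C4 epimer)
Conditions: p-TsOH·H2O (cat.), THF/H2O, rt
Reagents that add atoms: water, O
Why: Acid-catalysed solvolysis (SN1 exchange) of a benzylic ether: C4 is benzylic to the trioxygenated ring A, so mild acid ionises the methyl ether and excess water captures the cation; C2 and C3 take no part, and either C4 epimer serves.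

Step 12
Reactants: 18 benzyl 2-[(2R,3R)-5,7-bis(benzyloxy)-2-(4-(benzyloxy)phenyl)-4-hydroxychroman-3-yl]-4-[5,7-bis(benzyloxy)-4-oxo-4H-chromen-2-yl]phenyl carbonate
Product: 19 benzyl 2-[(2R,3S)-5,7-bis(benzyloxy)-2-(4-(benzyloxy)phenyl)-4-oxochroman-3-yl]-4-[5,7-bis(benzyloxy)-4-oxo-4H-chromen-2-yl]phenyl carbonate
Conditions: Dess–Martin periodinane, NaHCO3, CH2Cl2, 0 °C to rt
Reagents that add atoms: none
Why: Dess–Martin oxidation of a secondary benzylic alcohol to the aryl ketone under buffered, non-basic conditions; both C4 epimers converge, C2 is untouched, and any enolisation at C3 returns the favoured 2,3-trans isomer.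

Step 13
Reactants: 19 benzyl 2-[(2R,3S)-5,7-bis(benzyloxy)-2-(4-(benzyloxy)phenyl)-4-oxochroman-3-yl]-4-[5,7-bis(benzyloxy)-4-oxo-4H-chromen-2-yl]phenyl carbonate
Product: 20 (2R,3S)-3-[5-(5,7-dihydroxy-4-oxo-4H-chromen-2-yl)-2-hydroxyphenyl]-5,7-dihydroxy-2-(4-hydroxyphenyl)chroman-4-one
Conditions: H2 (1 atm), 10% Pd/C, THF/MeOH, rt
Reagents that add atoms: none
Why: Catalytic hydrogenolysis cleaves the five benzyl ethers and the benzyl carbonate (which then loses CO2) in one neutral operation, so the epimerisable C3 and the hydroxyl next to the ketone meet neither acid nor base; benzylic O–CH2Ph bonds should be cleaved much faster than the aryl ketone or the chromone double bond is reduced.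

## Compound list

1 | 2,4,6-trihydroxyacetophenone | CC(=O)c1c(O)cc(O)cc1O | starting material
2 | 1-[2,4-bis(benzyloxy)-6-hydroxyphenyl]ethan-1-one | CC(=O)c1c(O)cc(OCc2ccccc2)cc1OCc1ccccc1 | intermediate
3 | 3-bromo-4-hydroxybenzaldehyde | O=Cc1ccc(O)c(Br)c1 | starting material
4 | 3-bromo-4-(methoxymethoxy)benzaldehyde | COCOc1ccc(C=O)cc1Br | intermediate
5 | (E)-1-[2,4-bis(benzyloxy)-6-hydroxyphenyl]-3-[3-bromo-4-(methoxymethoxy)phenyl]prop-2-en-1-one | COCOc1ccc(/C=C/C(=O)c2c(O)cc(OCc3ccccc3)cc2OCc2ccccc2)cc1Br | intermediate
6 | 5,7-bis(benzyloxy)-2-[3-bromo-4-(methoxymethoxy)phenyl]-4H-chromen-4-one | COCOc1ccc(-c2cc(=O)c3c(OCc4ccccc4)cc(OCc4ccccc4)cc3o2)cc1Br | intermediate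
7 | 4-(benzyloxy)benzaldehyde | O=Cc1ccc(OCc2ccccc2)cc1 | starting material
8 | 1-(benzyloxy)-4-ethenylbenzene | C=Cc1ccc(OCc2ccccc2)cc1 | intermediate
9 | 5,7-bis(benzyloxy)-2-{3-[(E)-2-(4-(benzyloxy)phenyl)ethenyl]-4-(methoxymethoxy)phenyl}-4H-chromen-4-one | COCOc1ccc(-c2cc(=O)c3c(OCc4ccccc4)cc(OCc4ccccc4)cc3o2)cc1/C=C/c1ccc(OCc2ccccc2)cc1 | intermediate
10 | 5,7-bis(benzyloxy)-2-{3-[(E)-2-(4-(benzyloxy)phenyl)ethenyl]-4-hydroxyphenyl}-4H-chromen-4-one | Oc1ccc(-c2cc(=O)c3c(OCc4ccccc4)cc(OCc4ccccc4)cc3o2)cc1/C=C/c1ccc(OCc2ccccc2)cc1 | intermediate
11 | benzyl 4-[5,7-bis(benzyloxy)-4-oxo-4H-chromen-2-yl]-2-[(E)-2-(4-(benzyloxy)phenyl)ethenyl]phenyl carbonate | O=C(OCc1ccccc1)Oc1ccc(-c2cc(=O)c3c(OCc4ccccc4)cc(OCc4ccccc4)cc3o2)cc1/C=C/c1ccc(OCc2ccccc2)cc1 | intermediate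
12 | 2,4,6-trihydroxybenzaldehyde | O=Cc1c(O)cc(O)cc1O | starting material
13 | 2,4-bis(benzyloxy)-6-hydroxybenzaldehyde | O=Cc1c(O)cc(OCc2ccccc2)cc1OCc1ccccc1 | intermediate
14 | trimethyl orthoformate | COC(OC)OC | starting material
15 | 3,5-bis(benzyloxy)-2-(dimethoxymethyl)phenol | COC(OC)c1c(O)cc(OCc2ccccc2)cc1OCc1ccccc1 | intermediate
16 | 3,5-bis(benzyloxy)-6-(methoxymethylidene)cyclohexa-2,4-dien-1-one (reacts as its O-protonated ion pair) | COC=C1C(=O)C=C(OCc2ccccc2)C=C1OCc1ccccc1 | intermediate
17 | benzyl 2-[(2R,3R,4R)-5,7-bis(benzyloxy)-2-(4-(benzyloxy)phenyl)-4-methoxychroman-3-yl]-4-[5,7-bis(benzyloxy)-4-oxo-4H-chromen-2-yl]phenyl carbonate | CO[C@H]1c2c(OCc3ccccc3)cc(OCc3ccccc3)cc2O[C@@H](c2ccc(OCc3ccccc3)cc2)[C@@H]1c1cc(-c2cc(=O)c3c(OCc4ccccc4)cc(OCc4ccccc4)cc3o2)ccc1OC(=O)OCc1ccccc1 | intermediate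
18 | benzyl 2-[(2R,3R)-5,7-bis(benzyloxy)-2-(4-(benzyloxy)phenyl)-4-hydroxychroman-3-yl]-4-[5,7-bis(benzyloxy)-4-oxo-4H-chromen-2-yl]phenyl carbonate (C4 configuration not defined) | OC1c2c(OCc3ccccc3)cc(OCc3ccccc3)cc2O[C@@H](c2ccc(OCc3ccccc3)cc2)[C@@H]1c1cc(-c2cc(=O)c3c(OCc4ccccc4)cc(OCc4ccccc4)cc3o2)ccc1OC(=O)OCc1ccccc1 | intermediate
19 | benzyl 2-[(2R,3S)-5,7-bis(benzyloxy)-2-(4-(benzyloxy)phenyl)-4-oxochroman-3-yl]-4-[5,7-bis(benzyloxy)-4-oxo-4H-chromen-2-yl]phenyl carbonate | O=C1c2c(OCc3ccccc3)cc(OCc3ccccc3)cc2O[C@@H](c2ccc(OCc3ccccc3)cc2)[C@@H]1c1cc(-c2cc(=O)c3c(OCc4ccccc4)cc(OCc4ccccc4)cc3o2)ccc1OC(=O)OCc1ccccc1 | intermediate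
20 | (2R,3S)-3-[5-(5,7-dihydroxy-4-oxo-4H-chromen-2-yl)-2-hydroxyphenyl]-5,7-dihydroxy-2-(4-hydroxyphenyl)chroman-4-one | O=C1c2c(O)cc(O)cc2O[C@@H](c2ccc(O)cc2)[C@@H]1c1cc(-c2cc(=O)c3c(O)cc(O)cc3o2)ccc1O | target

## Step count and risks

Total step count: 13.

Longest linear sequence: 10 steps (steps 1, 3, 4, 6, 7, 8, 10, 11, 12, 13).

**Step 10 (key step, proposed new method).**
- The strongly stabilised oxocarbenium ion may be only loosely paired with the chiral anion, which would give poor facial selectivity.
- The chromone carbonyl may bind the acid and slow turnover.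
- The 1,2-diarylethene is a weaker and bulkier nucleophile than a styrene, so self-condensation of the ionised acetal or acid-induced loss of methanol from the product could take over.
- Fallback: set out from 11, 13 and 14 and run the parent three-component coupling with an achiral acid (TfOH or Sc(OTf)3, CH2Cl2, 0 °C), the established acid-promoted 4-alkoxyflavan synthesis. Regiochemistry and the trans relationship are still dictated by the substrate. This would give 17 as a racemate, that is, together with its (2S,3S,4S)-enantiomer F1. The enantiomers are then separated by preparative chromatography on a chiral stationary phase, and the route is rejoined at 17.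

**Step 11.**
- The C4 cation may lose the C3 proton and form a 3-aryl-2H-chromene.
- It may be captured by an electron-rich ring of a second molecule, giving oligomers.
- The neighbouring carbonate may migrate to the new hydroxyl.
- Fallback: set out from 17 and oxidise C4 directly with DDQ in CH2Cl2/pH 7 buffer. Hydride abstraction from the doubly activated C4–H gives the methoxy-oxocarbenium ion, water adds, and the hemiketal collapses to the ketone. The route is rejoined at 19 without passing through 18.

**Step 13.**
- Cleavage of six benzylic C–O bonds may stall on sparingly soluble partly deprotected material.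
- Longer exposure may reduce the chromone double bond or open ring C by hydrogenolysis of the benzylic C2–O1 bond.
- Fallback: set out from 19 and remove the benzyl groups without hydrogen, using BCl3 and pentamethylbenzene as cation scavenger in CH2Cl2 at −78 °C. The carbonate falls apart on work-up, and the route arrives at 20.

**Step 4.**
- The hydrogen iodide formed may strip the methoxymethyl group, or the 5-benzyl group next to the carbonyl, and give mixtures.
- Fallback: set out from 5 and separate ring closure from dehydrogenation. NaOAc in refluxing EtOH would give racemic 5,7-bis(benzyloxy)-2-[3-bromo-4-(methoxymethoxy)phenyl]chroman-4-one F2, and DDQ in refluxing dioxane would dehydrogenate it, returning to the route at 6.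

**Step 9.**
- Statistical over- and under-alkylation and some C-benzylation of the very electron-rich ring may erode the selectivity.
- Fallback: set out from 12 and benzylate exhaustively (excess BnBr, K2CO3, DMF, 60 °C) to 2,4,6-tris(benzyloxy)benzaldehyde F3. One ortho benzyl ether is then cleaved by chelation-controlled dealkylation with MgBr2·OEt2 in toluene/Et2O at reflux, returning to the route at 13.

## Further compounds

F1 | step 10 | benzyl 2-[(2S,3S,4S)-5,7-bis(benzyloxy)-2-(4-(benzyloxy)phenyl)-4-methoxychroman-3-yl]-4-[5,7-bis(benzyloxy)-4-oxo-4H-chromen-2-yl]phenyl carbonate (enantiomer of 17) | CO[C@@H]1c2c(OCc3ccccc3)cc(OCc3ccccc3)cc2O[C@H](c2ccc(OCc3ccccc3)cc2)[C@H]1c1cc(-c2cc(=O)c3c(OCc4ccccc4)cc(OCc4ccccc4)cc3o2)ccc1OC(=O)OCc1ccccc1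
F0 | step 11 | none | none
F0 | step 13 | none | none
F2 | step 4 | racemic 5,7-bis(benzyloxy)-2-[3-bromo-4-(methoxymethoxy)phenyl]chroman-4-one | COCOc1ccc(C2CC(=O)c3c(OCc4ccccc4)cc(OCc4ccccc4)cc3O2)cc1Br
F3 | step 9 | 2,4,6-tris(benzyloxy)benzaldehyde | O=Cc1c(OCc2ccccc2)cc(OCc2ccccc2)cc1OCc1ccccc1
A1 | alternative 1 | syn-3-[4-(benzyloxy)phenyl]-2-[2-(benzyloxy)-5-(5,7-bis(benzyloxy)-4-oxo-4H-chromen-2-yl)phenyl]-3-(tert-butyldimethylsilyloxy)-1-(2,4,6-trihydroxyphenyl)propan-1-one | O=C(c1c(O)cc(O)cc1O)[C@@H](c1cc(-c2cc(=O)c3c(OCc4ccccc4)cc(OCc4ccccc4)cc3o2)ccc1OCc1ccccc1)[C@H](O[Si](C)(C)C(C)(C)C)c1ccc(OCc2ccccc2)cc1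
A2 | alternative 1 | 6-[syn-6-(4-(benzyloxy)phenyl)-5-(2-(benzyloxy)-5-(5,7-bis(benzyloxy)-4-oxo-4H-chromen-2-yl)phenyl)-6-(tert-butyldimethylsilyloxy)-2,4-dioxohexyl]-2,2-dimethyl-4H-1,3-dioxin-4-one | CC1(C)OC(=O)C=C(CC(=O)CC(=O)[C@@H](c2cc(-c3cc(=O)c4c(OCc5ccccc5)cc(OCc5ccccc5)cc4o3)ccc2OCc2ccccc2)[C@H](O[Si](C)(C)C(C)(C)C)c2ccc(OCc3ccccc3)cc2)O1
A3 | alternative 2 | (2R,3S)-2-[4-(benzyloxy)phenyl]-3-[2-(benzyloxy)-5-(5,7-bis(benzyloxy)-4-oxo-4H-chromen-2-yl)phenyl]-2,3-dihydro-4H-pyran-4-one | O=C1C=CO[C@@H](c2ccc(OCc3ccccc3)cc2)[C@@H]1c1cc(-c2cc(=O)c3c(OCc4ccccc4)cc(OCc4ccccc4)cc3o2)ccc1OCc1ccccc1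
A4 | alternative 2 | 2-{4-(benzyloxy)-3-[(1Z,3E)-4-methoxy-2-(trimethylsilyloxy)buta-1,3-dien-1-yl]phenyl}-5,7-bis(benzyloxy)-4H-chromen-4-one | CO/C=C/C(O[Si](C)(C)C)=C/c1cc(-c2cc(=O)c3c(OCc4ccccc4)cc(OCc4ccccc4)cc3o2)ccc1OCc1ccccc1
A5 | alternative 3 | (2R,3S)-5,7-bis(benzyloxy)-3-[2-(benzyloxy)-5-(5,7-bis(benzyloxy)-4-oxo-4H-chromen-2-yl)phenyl]-2-(4-hydroxyphenyl)chroman-4-one | O=C1c2c(OCc3ccccc3)cc(OCc3ccccc3)cc2O[C@@H](c2ccc(O)cc2)[C@@H]1c1cc(-c2cc(=O)c3c(OCc4ccccc4)cc(OCc4ccccc4)cc3o2)ccc1OCc1ccccc1
A6 | alternative 3 | (2R)-1-[2,4-bis(benzyloxy)-6-hydroxyphenyl]-2-[2-(benzyloxy)-5-(5,7-bis(benzyloxy)-4-oxo-4H-chromen-2-yl)phenyl]-3-(4-hydroxyphenyl)propan-1-one | O=C(c1c(O)cc(OCc2ccccc2)cc1OCc1ccccc1)[C@@H](c1cc(-c2cc(=O)c3c(OCc4ccccc4)cc(OCc4ccccc4)cc3o2)ccc1OCc1ccccc1)Cc1ccc(O)cc1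
A7 | alternative 3 | 4-{(2R)-3-[2,4-bis(benzyloxy)-6-hydroxyphenyl]-2-[2-(benzyloxy)-5-(5,7-bis(benzyloxy)-4-oxo-4H-chromen-2-yl)phenyl]-3-oxopropylidene}cyclohexa-2,5-dien-1-one | O=C(c1c(O)cc(OCc2ccccc2)cc1OCc1ccccc1)[C@@H](c1cc(-c2cc(=O)c3c(OCc4ccccc4)cc(OCc4ccccc4)cc3o2)ccc1OCc1ccccc1)C=C1C=CC(=O)C=C1
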